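**Plan**

1. Gibberellane numbering is used for every compound, with α/β as in the target: ring A = C1–C5, C10; ring B = C5, C6, C8, C9, C10; rings C and D = C8, C9, C11–C16; C7 on C6; C18 and C19 on C4 (TBS, TBDPS, TES, TMS = the usual silyl groups).
2. Cuts, in order: C7 acid to CH2OH; the C10–O lactone bond and 1β-OH to a 1β,10β-epoxide of a Δ1(10) 19-acid; then C4–C5 of ring A (retro ester-enolate Claisen) to a δ-lactone C19(=O)–O–C1 on a ring B cyclopentene; then C1–C2 (vinylogous aldol), C10–C1 (formylation), C13–C16 (ketyl–alkyne), C8–C14 and C9–C11 (Diels–Alder), C8–C15.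
3. Enabling feature: C19 on C4 and the oxygen-bearing C1 flank the ring fusion C5–C10, so with C5=C10 as a ring B alkene the chain C4=C19–O–C1–C10=C5 is a Claisen array; the ester bond C19–O–C1 is absent from the target, serves as a tether and is cleaved in the event itself.
4. Forward order: ring B (chiral pool) → ring C → ring D → temporary δ-lactone → ring A (last ring of the carbon skeleton) → γ-lactone by epoxide opening → C7 oxidation.
5. Stereochemistry: C6 from (S)-4-silyloxycyclopentenone (anti radical addition); C8 and C9 from the anti, suprafacial Diels–Alder; C13 from the bridge; C1 (temporary, S) from a Ti/BINOL aldol; C3 from 1,3-anti reduction; C4 and C5 from the Claisen; C1 (final) and C10 from 3-OH-directed epoxidation and opening with inversion at C10.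

Key step: step 16

Assumption: the Ti(OiPr)4/(S)-BINOL catalyst is taken to add the dienol ether to the Si face of the enal, as in related BINOL–titanium carbonyl additions; if the sense is the reverse on this substrate, the (R)-ligand is used in step 13.

**Route**

Step 1
Reactants: 1 (S)-4-(tert-butyldimethylsilyloxy)cyclopent-2-en-1-one
Product: 2 (3R,4S)-3-(hydroxymethyl)-4-(tert-butyldimethylsilyloxy)cyclopentan-1-one
Conditions: MeOH, Ph2CO (0.2 equiv), hν (350 nm), rt
Reagents that add atoms: methanol, CO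
Why: Benzophenone-sensitized radical conjugate hydroxymethylation (Giese-type addition) should put the hydroxymethyl radical on the enone β-carbon anti to the silyloxy group, which sets C6.

Step 2
Reactants: 2 (3R,4S)-3-(hydroxymethyl)-4-(tert-butyldimethylsilyloxy)cyclopentan-1-one
Product: 4 (S)-4-[(tert-butyldiphenylsilyloxy)methyl]cyclopent-2-en-1-one, via bis-silyl ketone 3 (not isolated)
Conditions: TBDPSCl, imidazole, CH2Cl2, 0 °C to rt; then DBU, 0 °C
Reagents that add atoms: tert-butyl(chloro)diphenylsilane, CC(C)(C)[Si](Cl)(c1ccccc1)c1ccccc1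
Why: Silylation of the primary alcohol followed by base-induced β-elimination (E1cB) of the silanol should give the 4-substituted cyclopentenone (C8=C9) without touching C6.

Step 3
Reactants: 4 (S)-4-[(tert-butyldiphenylsilyloxy)methyl]cyclopent-2-en-1-one
Product: 5 (S)-4-[(tert-butyldiphenylsilyloxy)methyl]-2-(phenylselanyl)cyclopent-2-en-1-one
Conditions: PhSeCl, pyridine, CH2Cl2, 0 °C to rt
Reagents that add atoms: phenylselenenyl chloride, Cl[Se]c1ccccc1
Why: α-Selenenylation of an enone (addition–elimination with PhSeCl–pyridine) should place selenium on C9 and so mark where the double bond is to be restored after β-substitution.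

Step 4
Reactants: 5 (S)-4-[(tert-butyldiphenylsilyloxy)methyl]-2-(phenylselanyl)cyclopent-2-en-1-one
Product: 8 (S)-4-[(tert-butyldiphenylsilyloxy)methyl]-3-(prop-2-yn-1-yl)cyclopent-2-en-1-one, via seleno ketone 6 (not isolated), via selenoxide 7 (not isolated)
Conditions: CH2=C=CHSnBu3, TiCl4, CH2Cl2, −78 °C; aq. NaHCO3 work-up; then H2O2, pyridine, CH2Cl2, 0 °C to rt
Reagents that add atoms: tributyl(propa-1,2-dien-1-yl)stannane, C=C=C[Sn](CCCC)(CCCC)CCCC
Why: Lewis acid-mediated conjugate propargylation (SE2′ transfer from the allenylstannane) should add C15–C17 to C8 anti to the C6 substituent, and selenoxide syn-elimination, possible only towards H-8, should restore the C8=C9 enone.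

Step 5
Reactants: 9 but-3-en-2-one
Product: 10 2-(tert-butyldimethylsilyloxy)buta-1,3-diene
Conditions: TBSOTf, Et3N, Et2O, 0 °C
Reagents that add atoms: tert-butyldimethylsilyl trifluoromethanesulfonate, CC(C)(C)[Si](C)(C)OS(=O)(=O)C(F)(F)F
Why: Soft enolization and O-silylation of the methyl ketone should give the 2-silyloxy diene.

Step 6
Reactants: 8 (S)-4-[(tert-butyldiphenylsilyloxy)methyl]-3-(prop-2-yn-1-yl)cyclopent-2-en-1-one; 10 2-(tert-butyldimethylsilyloxy)buta-1,3-diene
Product: 12 cis-fused B/C diketone (C10=O; C13=O; 8β-propargyl; 9β-H; 6β-CH2OTBDPS), via silyl enol ether adduct 11 (not isolated)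
Conditions: AlBr3/AlMe3 (0.2 equiv), PhMe–CH2Cl2, −20 to 0 °C; then 1 M HCl, THF
Reagents that add atoms: none
Why: Lewis acid-promoted Diels–Alder reaction in which the nucleophilic CH2 terminus of the diene should bond to the enone β-carbon C8 (so the oxygen ends on C13) and the diene should add suprafacially and anti to the C6 substituent, which sets quaternary C8 and C9 with the cis B/C fusion; acid then unmasks the C13 ketone.

Step 7
Reactants: 12 cis-fused B/C diketone
Product: 13 tricyclic B/C/D diol (13-OH; 16-methylene; C10 carbinol as epimers; 6β-CH2OTBDPS)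
Conditions: SmI2 (excess), HMPA, t-BuOH, THF, 0 °C to rt
Reagents that add atoms: none
Why: SmI2 ketyl–alkyne reductive cyclization (5-exo-dig): only the C13 ketyl can reach C16 without building a strained bicyclo[2.2.1] ring, the bridge fixes C13, and the excess reagent should take the C10 ketone to the carbinol that step 8 re-oxidizes.

Step 8
Reactants: 13 tricyclic B/C/D diol
Product: 14 tricyclic hydroxy ketone (C10=O; 13-OH; 16-methylene; 6β-CH2OTBDPS)
Conditions: Dess–Martin periodinane, NaHCO3, CH2Cl2, rt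
Reagents that add atoms: none
Why: Dess–Martin oxidation should return the C10 ketone from either epimer and cannot touch the tertiary 13-OH.

Step 9
Reactants: 14 tricyclic hydroxy ketone
Product: 15 13-O-TES tricyclic ketone
Conditions: TESOTf, 2,6-lutidine, CH2Cl2, −78 to 0 °C
Reagents that add atoms: triethylsilyl trifluoromethanesulfonate, CC[Si](CC)(CC)OS(=O)(=O)C(F)(F)F
Why: Silyl triflate silylation of the tertiary allylic alcohol should mask 13-OH, which would otherwise direct the later epoxidation to C16=C17.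

Step 10
Reactants: 15 13-O-TES tricyclic ketone
Product: 17 C5=C10 enol triflate, via potassium enolate 16 (not isolated)
Conditions: KN(SiMe3)2, THF, −78 °C; then PhNTf2
Reagents that add atoms: N-phenylbis(trifluoromethanesulfonimide), O=S(=O)(N(c1ccccc1)S(=O)(=O)C(F)(F)F)C(F)(F)F
Why: Kinetic enolization at the C5 methylene (C9 is a hindered ring-fusion methine) and O-triflation should give the C5=C10 enol triflate regioselectively.

Step 11
Reactants: 17 C5=C10 enol triflate
Product: 18 ring B enal (C1 aldehyde on C10; C5=C10; 13-OTES; 6β-CH2OTBDPS)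
Conditions: Pd(PPh3)4 (cat.), CO (1 atm), Bu3SnH (slow addition), LiCl, THF, 50 °C
Reagents that add atoms: carbon monoxide, [C-]#[O+]
Why: Palladium-catalyzed reductive carbonylation (formylation) of an enol triflate should install C1 as the aldehyde on C10.

Step 12
Reactants: 19 methyl 2-methyl-3-oxobutanoate
Product: 21 1-methoxy-2-methyl-1,3-bis(trimethylsilyloxy)buta-1,3-diene, via mono-silyl enol ether 20 (not isolated)
Conditions: Me3SiCl, Et3N, hexane, rt; then LiN(iPr)2, THF, −78 °C; Me3SiCl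
Reagents that add atoms: chlorotrimethylsilane, C[Si](C)(C)Cl
Why: Two-stage enol silylation of a β-keto ester should give the bis-silyl dienol ether that carries C2, C3, C4, C18 and C19.

Step 13
Reactants: 18 ring B enal; 21 1-methoxy-2-methyl-1,3-bis(trimethylsilyloxy)buta-1,3-diene
Product: 23 (1S)-δ-hydroxy β-keto methyl ester on C10 (C1 carbinol; C3 ketone; C4 methyl as epimers), via bis-silyl aldol adduct 22 (not isolated)
Conditions: Ti(OiPr)4/(S)-BINOL (10 mol%), 4 Å MS, THF, −78 to −20 °C; then aq. citric acid, MeOH, 0 °C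
Reagents that add atoms: none
Why: Catalytic enantioselective vinylogous Mukaiyama aldol reaction in which the titanium–BINOL complex should direct the γ-carbon (C2) of the dienol ether to the Si face of the aldehyde, which sets the temporary (1S) carbinol.

Step 14
Reactants: 23 (1S)-δ-hydroxy β-keto methyl ester
Product: 24 (1S,3S)-anti-diol methyl ester
Conditions: Me4NBH(OAc)3, MeCN–AcOH, −30 °C
Reagents that add atoms: none
Why: Evans–Saksena reduction (hydride delivered within the C1 alkoxyborohydride chelate) should give the 1,3-anti diol and so set C3 from C1.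

Step 15
Reactants: 24 (1S,3S)-anti-diol methyl ester
Product: 25 δ-lactone C19(=O)–O–C1 (3-OH cis to the ring B cyclopentenyl group at C1; C4 epimers)
Conditions: PPTS (cat.), CH2Cl2, rt
Reagents that add atoms: none
Why: Acid-catalyzed lactonization of the δ-hydroxy ester should close the six-membered lactone that ties C19 to the C1 oxygen.

Step 16
Reactants: 25 δ-lactone C19(=O)–O–C1
Product: 28 ring A hydroxy acid (C1=C10; 3β-OH; 4β-CH3; 4α-CO2H; 5β-H), via silyl ketene acetal 26 (not isolated), via silyl ester 27 (not isolated)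
Conditions: LiN(iPr)2 (2.5 equiv), Me3SiCl–Et3N, THF, −78 °C to rt; PhMe, 100 °C; then aq. citric acid, THF, 0 °C
Reagents that add atoms: none
Why: Deprotonation at C4 with in situ silylation gives the lactone silyl ketene acetal (3-OH is masked at the same time as its TMS ether, so the β-oxygen is not expelled), which on heating should undergo a [3,3] sigmatropic shift through C4=C19–O–C1–C10=C5, the C1–O bond breaking as C4–C5 forms. This is the ester-enolate (Ireland–Claisen) rearrangement in its lactone-to-carbocycle form, known for 6-alkenyl δ-lactones. Ring A is closed by the single new bond C4–C5 in a six-membered pericyclic transition state that is forced into a boat, because C2–C3 already ties C4 to C1 (a bicyclo[2.2.2] array). C5 is set by chirality transfer from C1: the oxygen leaves C1 and C4 enters C5 on the same (α) face of the C1–C10=C5 allyl unit, which is also the face anti to the C6 substituent, so tether and substrate are matched. C4 is set by the ring-locked ketene acetal geometry and the boat, which place C19 cis to C6 (α) and the methyl β, while C3 is carried through unchanged. The step needs chemoselective enolization of the lactone, secured because no other acidic C–H is present (C7 is a silyl ether, 13-OH a TES ether).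

Step 17
Reactants: 28 ring A hydroxy acid
Product: 30 19,10-lactone 1β,3β-diol (13-OTES; C7 as CH2OTBDPS), via epoxy acid 29 (not isolated)
Conditions: VO(acac)2 (cat.), t-BuOOH, CH2Cl2, 0 °C to rt; then PPTS (cat.)
Reagents that add atoms: tert-butyl hydroperoxide, CC(C)(C)OO
Why: Hydroxyl-directed vanadium-catalyzed epoxidation should deliver oxygen from the homoallylic axial 3β-OH to the β face of C1=C10, and the C19 acid on the α face should open the epoxide at tertiary C10 with inversion (5-exo, anti), which closes the γ-lactone and sets C10 (α-O) and C1 (β-OH).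

Step 18
Reactants: 30 19,10-lactone 1β,3β-diol (13-OTES; C7 as CH2OTBDPS)
Product: 31 7-hydroxymethyl tetraol lactone (1β,3β,13-triol; C7 as CH2OH)
Conditions: HF·pyridine, THF–pyridine, 0 °C to rt
Reagents that add atoms: none
Why: Fluoride-mediated desilylation under non-basic conditions should free 13-OH and the C7 carbinol without retro-aldol epimerization at C3.

Step 19
Reactants: 31 7-hydroxymethyl tetraol lactone
Product: 33 GA55, via C7 aldehyde 32 (not isolated)
Conditions: TEMPO (cat.), PhI(OAc)2, MeCN–H2O, rt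
Reagents that add atoms: water, O
Why: Nitroxyl-catalyzed oxidation selective for primary alcohols should take C7 through the aldehyde hydrate to the acid and leave the hindered axial secondary and the tertiary hydroxyls.

**Compound list**

1 | (S)-4-(tert-butyldimethylsilyloxy)cyclopent-2-en-1-one | O=C1C=C[C@@H](O[Si](C)(C)C(C)(C)C)C1 | starting material
2 | (3R,4S)-3-(hydroxymethyl)-4-(tert-butyldimethylsilyloxy)cyclopentan-1-one | O=C1C[C@H](CO)[C@@H](O[Si](C)(C)C(C)(C)C)C1 | intermediate
3 | (3R,4S)-3-[(tert-butyldiphenylsilyloxy)methyl]-4-(tert-butyldimethylsilyloxy)cyclopentan-1-one | O=C1C[C@H](CO[Si](c2ccccc2)(c2ccccc2)C(C)(C)C)[C@@H](O[Si](C)(C)C(C)(C)C)C1 | intermediate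
4 | (S)-4-[(tert-butyldiphenylsilyloxy)methyl]cyclopent-2-en-1-one | O=C1C=C[C@@H](CO[Si](c2ccccc2)(c2ccccc2)C(C)(C)C)C1 | intermediate
5 | (S)-4-[(tert-butyldiphenylsilyloxy)methyl]-2-(phenylselanyl)cyclopent-2-en-1-one | O=C1C([Se]c2ccccc2)=C[C@@H](CO[Si](c2ccccc2)(c2ccccc2)C(C)(C)C)C1 | intermediate
6 | 3,4-trans-2-(phenylselanyl)-3-(prop-2-yn-1-yl)-4-[(tert-butyldiphenylsilyloxy)methyl]cyclopentan-1-one (C2 epimers) | O=C1C[C@H](CO[Si](c2ccccc2)(c2ccccc2)C(C)(C)C)[C@@H](CC#C)C1[Se]c1ccccc1 | intermediate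
7 | selenoxide of 6 | O=C1C[C@H](CO[Si](c2ccccc2)(c2ccccc2)C(C)(C)C)[C@@H](CC#C)C1[Se](=O)c1ccccc1 | intermediate
8 | (S)-4-[(tert-butyldiphenylsilyloxy)methyl]-3-(prop-2-yn-1-yl)cyclopent-2-en-1-one | C#CCC1=CC(=O)C[C@@H]1CO[Si](c1ccccc1)(c1ccccc1)C(C)(C)C | intermediate
9 | but-3-en-2-one | CC(=O)C=C | starting material
10 | 2-(tert-butyldimethylsilyloxy)buta-1,3-diene | C=CC(=C)O[Si](C)(C)C(C)(C)C | intermediate
11 | Diels–Alder adduct: cis-fused B/C bicycle with C10 ketone, C12=C13 TBS enol ether, 8β-propargyl, 9β-H, 6β-CH2OTBDPS | C#CC[C@]12CC(O[Si](C)(C)C(C)(C)C)=CC[C@H]1C(=O)C[C@@H]2CO[Si](c1ccccc1)(c1ccccc1)C(C)(C)C | intermediate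
12 | cis-fused B/C diketone (C10=O, C13=O, 8β-propargyl, 9β-H, 6β-CH2OTBDPS) | C#CC[C@]12CC(=O)CC[C@H]1C(=O)C[C@@H]2CO[Si](c1ccccc1)(c1ccccc1)C(C)(C)C | intermediate
13 | tricyclic B/C/D diol (13-OH, 16-methylene, C10 carbinol as epimers, 6β-CH2OTBDPS) | C=C1C[C@]23C[C@@]1(O)CC[C@H]2C(O)C[C@@H]3CO[Si](c1ccccc1)(c1ccccc1)C(C)(C)C | intermediate
14 | tricyclic hydroxy ketone (C10=O, 13-OH) | C=C1C[C@]23C[C@@]1(O)CC[C@H]2C(=O)C[C@@H]3CO[Si](c1ccccc1)(c1ccccc1)C(C)(C)C | intermediate
15 | 13-O-TES tricyclic ketone | C=C1C[C@]23C[C@@]1(O[Si](CC)(CC)CC)CC[C@H]2C(=O)C[C@@H]3CO[Si](c1ccccc1)(c1ccccc1)C(C)(C)C | intermediate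
16 | potassium C5=C10 enolate of 15 | [K+].C=C1C[C@]23C[C@@]1(O[Si](CC)(CC)CC)CC[C@H]2C([O-])=C[C@@H]3CO[Si](c1ccccc1)(c1ccccc1)C(C)(C)C | intermediate
17 | C5=C10 enol triflate | C=C1C[C@]23C[C@@]1(O[Si](CC)(CC)CC)CC[C@H]2C(OS(=O)(=O)C(F)(F)F)=C[C@@H]3CO[Si](c1ccccc1)(c1ccccc1)C(C)(C)C | intermediate
18 | ring B enal (C1 aldehyde on C10, C5=C10, 13-OTES, 6β-CH2OTBDPS) | C=C1C[C@]23C[C@@]1(O[Si](CC)(CC)CC)CC[C@H]2C(C=O)=C[C@@H]3CO[Si](c1ccccc1)(c1ccccc1)C(C)(C)C | intermediate
19 | methyl 2-methyl-3-oxobutanoate | COC(=O)C(C)C(C)=O | starting material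
20 | methyl 2-methyl-3-(trimethylsilyloxy)but-2-enoate | COC(=O)C(C)=C(C)O[Si](C)(C)C | intermediate
21 | 1-methoxy-2-methyl-1,3-bis(trimethylsilyloxy)buta-1,3-diene | COC(O[Si](C)(C)C)=C(C)C(=C)O[Si](C)(C)C | intermediate
22 | bis-silyl aldol adduct (1S; 1-OTMS; C3=C4 TMS enol ether) | C=C1C[C@]23C[C@@]1(O[Si](CC)(CC)CC)CC[C@H]2C(=C[C@@H]3CO[Si](c1ccccc1)(c1ccccc1)C(C)(C)C)[C@@H](O[Si](C)(C)C)CC(O[Si](C)(C)C)=C(C)C(=O)OC | intermediate
23 | (1S)-δ-hydroxy β-keto methyl ester on C10 (C4 epimers) | C=C1C[C@]23C[C@@]1(O[Si](CC)(CC)CC)CC[C@H]2C(=C[C@@H]3CO[Si](c1ccccc1)(c1ccccc1)C(C)(C)C)[C@@H](O)CC(=O)C(C)C(=O)OC | intermediate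
24 | (1S,3S)-anti-diol methyl ester (C4 epimers) | C=C1C[C@]23C[C@@]1(O[Si](CC)(CC)CC)CC[C@H]2C(=C[C@@H]3CO[Si](c1ccccc1)(c1ccccc1)C(C)(C)C)[C@@H](O)C[C@H](O)C(C)C(=O)OC | intermediate
25 | δ-lactone C19(=O)–O–C1, (1S,3S), 3-OH cis to the cyclopentenyl group (C4 epimers) | C=C1C[C@]23C[C@@]1(O[Si](CC)(CC)CC)CC[C@H]2C(=C[C@@H]3CO[Si](c1ccccc1)(c1ccccc1)C(C)(C)C)[C@@H]1C[C@H](O)C(C)C(=O)O1 | intermediate
26 | lactone silyl ketene acetal with 3-OTMS | C=C1C[C@]23C[C@@]1(O[Si](CC)(CC)CC)CC[C@H]2C(=C[C@@H]3CO[Si](c1ccccc1)(c1ccccc1)C(C)(C)C)[C@@H]1C[C@H](O[Si](C)(C)C)C(C)=C(O[Si](C)(C)C)O1 | intermediate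
27 | ring A acid as TMS ester with 3-OTMS (C1=C10) | C=C1C[C@]23C[C@@]1(O[Si](CC)(CC)CC)CC[C@H]2C4=CC[C@H](O[Si](C)(C)C)[C@@](C)(C(=O)O[Si](C)(C)C)[C@H]4[C@@H]3CO[Si](c1ccccc1)(c1ccccc1)C(C)(C)C | intermediate
28 | ring A hydroxy acid (C1=C10, 3β-OH, 4β-CH3, 4α-CO2H, 5β-H) | C=C1C[C@]23C[C@@]1(O[Si](CC)(CC)CC)CC[C@H]2C4=CC[C@H](O)[C@@](C)(C(=O)O)[C@H]4[C@@H]3CO[Si](c1ccccc1)(c1ccccc1)C(C)(C)C | intermediate
29 | 1β,10β-epoxy acid | C=C1C[C@]23C[C@@]1(O[Si](CC)(CC)CC)CC[C@H]2[C@@]45O[C@@H]4C[C@H](O)[C@@](C)(C(=O)O)[C@H]5[C@@H]3CO[Si](c1ccccc1)(c1ccccc1)C(C)(C)C | intermediate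
30 | 19,10-lactone 1β,3β-diol (13-OTES, C7 as CH2OTBDPS) | C=C1C[C@]23C[C@@]1(O[Si](CC)(CC)CC)CC[C@H]2[C@@]12OC(=O)[C@@](C)([C@H]1[C@@H]3CO[Si](c4ccccc4)(c4ccccc4)C(C)(C)C)[C@@H](O)C[C@H]2O | intermediate
31 | 7-hydroxymethyl tetraol lactone | C=C1C[C@]23C[C@@]1(O)CC[C@H]2[C@@]12OC(=O)[C@@](C)([C@H]1[C@@H]3CO)[C@@H](O)C[C@H]2O | intermediate
32 | C7 aldehyde | C=C1C[C@]23C[C@@]1(O)CC[C@H]2[C@@]12OC(=O)[C@@](C)([C@H]1[C@@H]3C=O)[C@@H](O)C[C@H]2O | intermediate
33 | GA55 | C=C1C[C@]23C[C@@]1(O)CC[C@H]2[C@@]12OC(=O)[C@@](C)([C@H]1[C@@H]3C(=O)O)[C@@H](O)C[C@H]2O | target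

**Count and risks**

Total steps: 19. Longest linear sequence: 17 (steps 1–4, 6–11, 13–19).

Step 16. The forced boat may make the shift so slow that desilylation, C-silylation or expulsion of the 3-silyloxy group from the ketene acetal comes first. The fallback closes ring A and the γ-lactone together by an oxidative radical cyclization. It sets out from enal 18. The aldol of step 13 is run with the (R)-BINOL catalyst and should give, through the (1R) bis-silyl adduct F1, the (1R) hydroxy keto ester F2. TBSOTf and 2,6-lutidine give the 1-O-TBS ether F3. Mn(OAc)3 in EtOH at 60 °C forms the C4 radical, which should add 6-endo to C5; the tertiary C10 radical is oxidized to the cation and trapped by the ester carbonyl with loss of methanol, which gives the 3-oxo 19,10-lactone F4. LiBH(s-Bu)3 at −78 °C should attack equatorially, because the axial 1β-silyloxy group blocks the β face, and give the 3β-alcohol F5. HF·pyridine removes the three silyl groups and the route is rejoined at tetraol 31.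

Step 6. The cycloaddition may stall because the dienophile β-carbon is fully substituted, or the Lewis acid may attack the terminal alkyne or strip the silyl group from the diene. The fallback uses a more reactive diene without Lewis acid and sets out from enone 8. Heating with commercial (E)-3-(tert-butyldimethylsilyloxy)-N,N-dimethylbuta-1,3-dien-1-amine in toluene should give, with the same regio- and facial sense, the amino silyl enol ether cycloadduct F6. Dilute HCl in THF hydrolyzes the enol ether and eliminates dimethylamine to give the enedione F7. Metal-free conjugate transfer hydrogenation (Hantzsch ester, dibenzylammonium trifluoroacetate) reduces C11=C12 only and the route is rejoined at diketone 12.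

Step 4. The allenylstannane may transfer allenyl as well as propargyl, TiCl4 may cleave the silyl ether, or the syn-elimination may be incomplete if selenium ends trans to H-8. The fallback brings in C15 and C16 as an acetate unit and sets out from enone 4 (step 3 is then not needed). A Mukaiyama–Michael addition of tert-butyl[(1-methoxyethenyl)oxy]dimethylsilane (LiClO4 cat., CH2Cl2) with silyl transfer should give the ester TBS enol ether F8, anti to the C6 substituent. (i-Bu)2AlH at −78 °C gives the aldehyde F9. The Ohira–Bestmann reagent with K2CO3 in MeOH gives the alkyne TBS enol ether F10. Saegusa–Ito dehydrogenation with Pd(OAc)2 in MeCN restores the C8=C9 enone and the route is rejoined at 8.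

**Further compounds**

F1 | step 16 | (1R) bis-silyl aldol adduct (C1 epimer of 22) | C=C1C[C@]23C[C@@]1(O[Si](CC)(CC)CC)CC[C@H]2C(=C[C@@H]3CO[Si](c1ccccc1)(c1ccccc1)C(C)(C)C)[C@H](O[Si](C)(C)C)CC(O[Si](C)(C)C)=C(C)C(=O)OC
F2 | step 16 | (1R)-δ-hydroxy β-keto methyl ester (C1 epimer of 23) | C=C1C[C@]23C[C@@]1(O[Si](CC)(CC)CC)CC[C@H]2C(=C[C@@H]3CO[Si](c1ccccc1)(c1ccccc1)C(C)(C)C)[C@H](O)CC(=O)C(C)C(=O)OC
F3 | step 16 | 1-O-TBS ether of F2 | C=C1C[C@]23C[C@@]1(O[Si](CC)(CC)CC)CC[C@H]2C(=C[C@@H]3CO[Si](c1ccccc1)(c1ccccc1)C(C)(C)C)[C@H](O[Si](C)(C)C(C)(C)C)CC(=O)C(C)C(=O)OC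
F4 | step 16 | 3-oxo 19,10-lactone with 1β-OTBS, 13-OTES and C7 as CH2OTBDPS | C=C1C[C@]23C[C@@]1(O[Si](CC)(CC)CC)CC[C@H]2[C@@]12OC(=O)[C@@](C)([C@H]1[C@@H]3CO[Si](c4ccccc4)(c4ccccc4)C(C)(C)C)C(=O)C[C@H]2O[Si](C)(C)C(C)(C)C
F5 | step 16 | 3β-alcohol of F4 | C=C1C[C@]23C[C@@]1(O[Si](CC)(CC)CC)CC[C@H]2[C@@]12OC(=O)[C@@](C)([C@H]1[C@@H]3CO[Si](c4ccccc4)(c4ccccc4)C(C)(C)C)[C@@H](O)C[C@H]2O[Si](C)(C)C(C)(C)C
F6 | step 6 | amino silyl enol ether cycloadduct (C11 dimethylamino, C12=C13 TBS enol ether, C10 ketone) | C#CC[C@]12CC(O[Si](C)(C)C(C)(C)C)=CC(N(C)C)[C@H]1C(=O)C[C@@H]2CO[Si](c1ccccc1)(c1ccccc1)C(C)(C)C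
F7 | step 6 | B/C enedione (C13=O conjugated with C11=C12, C10=O) | C#CC[C@]12CC(=O)C=C[C@H]1C(=O)C[C@@H]2CO[Si](c1ccccc1)(c1ccccc1)C(C)(C)C
F8 | step 4 | methyl 2-[3-(tert-butyldimethylsilyloxy)-5-[(tert-butyldiphenylsilyloxy)methyl]cyclopent-2-en-1-yl]acetate (trans) | COC(=O)C[C@H]1C=C(O[Si](C)(C)C(C)(C)C)C[C@@H]1CO[Si](c1ccccc1)(c1ccccc1)C(C)(C)C
F9 | step 4 | aldehyde from F8 | O=CC[C@H]1C=C(O[Si](C)(C)C(C)(C)C)C[C@@H]1CO[Si](c1ccccc1)(c1ccccc1)C(C)(C)C
F10 | step 4 | propargyl TBS enol ether from F9 | C#CC[C@H]1C=C(O[Si](C)(C)C(C)(C)C)C[C@@H]1CO[Si](c1ccccc1)(c1ccccc1)C(C)(C)C
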